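I decided to read these set-ups by one time, the time for which the radical scavenger holds the chain back, and I put the flasks on the board first.

| flask | substrate | partner | initiator | radical scavenger | time | remark |
|---|---|---|---|---|---|---|
| spring | 0.050 M | 0.0750 M (fed, over 3.00 h) | 1.2 mM | 0.50 mM | 6.0 h | all but partner at the start; partner goes in evenly over 3.00 h, the run ends at 6.0 h |
| noon | 0.050 M (fed, over 3.00 h) | 0.0750 M | 1.2 mM | 0.50 mM | 6.0 h | a stirred flask in which substrate is dosed at a steady rate over 3.00 h without added volume, worked up at 6.0 h |
| dawn | 0.050 M | 0.0750 M | 1.2 mM | 0.50 mM | 6.0 h | everything together in a closed stirred flask, run for 6.0 h |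
| summer | 0.050 M | 0.0750 M | 1.2 mM | 0.50 mM |  | a single well-mixed tank run continuously and read at steady state, 6.0 h in it on average |

    partner + first chain carrier ⇌ product + second chain carrier (K1 = 0.73, k1 = 840 M⁻¹ s⁻¹)
    substrate + second chain carrier → released group + first chain carrier (k2 = 1200 M⁻¹ s⁻¹)
    substrate + initiating radical → capped initiator + first chain carrier (k3 = 27000 M⁻¹ s⁻¹)
    initiator → 2 initiating radical (k4 = 3.6 × 10⁻⁵ s⁻¹)
    2 substrate → homo dimer (k5 = 0.0011 M⁻¹ s⁻¹)
    2 second chain carrier → ended chains A (k6 = 4 × 10⁶ M⁻¹ s⁻¹)
    second chain carrier + radical scavenger → ended chains B (k7 = 9.6 × 10⁵ M⁻¹ s⁻¹)

- percent here means substrate units held: one homo dimer counts as two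
- two of one species on the left: rate k times its square, two consumed each time
- the stated concentrations are those of everything mixed, before any reaction; amounts are the same in each set-up
- the feed brings no volume worth counting
- run time (spring): 6.0 h

- the set-up with the highest amount of product at the outlet or at the end, in percent of the substrate put in ("none" if the first two lie within 2 percentage points) (spring / noon / dawn / summer / none)
- amount of product at the outlet or at the end, in percent of the substrate put in, spring
- amount of product at the outlet or at the end, in percent of the substrate put in, noon
- amount of product at the outlet or at the end, in percent of the substrate put in, dawn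
- amount of product at the outlet or at the end, in percent of the substrate put in, summer

I reckoned dawn, where nothing is dosed. In dawn the substrate started into homo dimer at 0.0198 M h⁻¹, a first half-life of 2.53 h. The chain stood back at first, because the radical scavenger took the second chain carrier at 480 s⁻¹ while the substrate took it at 60.0 s⁻¹. So the initiator first had to supply one radical for each radical scavenger, two radicals per initiator broken, and that took 1.80 h. I call this time the dead time, the induction period of the chain.

By its end in dawn, I reckoned, the dimer rate had slowed by a factor of 2.94, with 58.3 % of the substrate remaining, and the radical supply had slowed by a factor of 1.26. Then the chain opened, pseudo-first-order in substrate at 0.399 h⁻¹, against 0.231 h⁻¹ for the dimer. Holding both rates at these values and letting the surviving substrate go entirely to one path or the other, I gave the chain its share of 63.4 %, which made 37.0 % product for dawn. My reckoning went no further than dawn.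

The forecast chose noon, with 39 % for spring, 60 % for noon, 39.5 % for dawn and 47 % for summer, so its dawn figure stood above mine. Its ground for the choice was this: “Dosing the substrate keeps its concentration low and so suppresses the dimer most”.

The simulation gave noon as best at 55.7 %, with 38.7 % for spring, 38.7 % for dawn and 47.0 % for summer. At the end of the run, homo dimer stood at 53.1 % of the substrate in dawn and 30.8 % in noon, and the loss I had reckoned up to the end of the dead time in dawn was 41.7 %. For the neighbour of spring charged with 0.0020 M of radical scavenger, the same reckoning gives a dead time of 13.8 h, longer than its 6.0 h run. That neighbour ended with 35.1 % of its radical scavenger charge still there and product at 2.66 %.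

All constants were set for the occasion; the result is computed.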